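**Plan**

- Retrosynthesis: the three silyl ethers come off last. Ring A is then cut at C8–C8a, C5–C6, C7–C8 and C4a–C5, which splits the protected flavanonol into a ring C diazoketone and a geranyl siloxyalkyne.
- This cut is possible because ring A carries oxygen on C5 and C7, the geranyl carbon C6 between them, hydrogen on C8, and is fused to the pyranone through C4a and C8a. C5 maps onto a ketene carbonyl, C6 and C7 onto the two carbons of an oxygen-polarized alkyne, and C8 onto a diazo carbon, so C6 and C8 are told apart while the ring is built.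
- The diazoketone is cut at the acyl–CHN2 bond, at O1–C8a and C4a–C8a-side carbon (oxalate Claisen, cyclodehydration) and at C2–C3 (glycolate aldol onto the ring B aldehyde). The alkyne is cut at its C–O bond and at the geranyl–alkyne bond.
- Forward order: C2–C3 aldol, ring C (step 7), diazoketone, ring A (step 13), global desilylation. Ring B is bought.
- Stereochemistry: C2 and C3 are both set by the auxiliary-controlled anti glycolate aldol of step 2 and are not touched afterwards. The E-alkene comes from geranyl bromide.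

Key step: step 13

Assumption: in the open-transition-state titanium aldol the L-phenylalanine-derived auxiliary is taken to expose the enolate face of its thiocarbonyl-chelated conformer, which leads to the (2R,3R) adduct drawn; if the other face reacted, the D-phenylalanine-derived auxiliary would be used and nothing else changes. 2-(Allyloxy)acetic acid and diallyl oxalate are taken as commercial.

**Route**

Step 1
Reactants: 1 (S)-4-benzyl-1,3-oxazolidine-2-thione; 2 2-(allyloxy)acetic acid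
Product: 3 (S)-3-[2-(allyloxy)acetyl]-4-benzyl-1,3-oxazolidine-2-thione
Conditions: EDC·HCl, DMAP (cat.), CH2Cl2, 0 °C → rt
Reagents that add atoms: none
Why: Carbodiimide-mediated N-acylation of the auxiliary is a standard way to load a glycolic acid, and the allyl ether is inert to it.

Step 2
Reactants: 3 (S)-3-[2-(allyloxy)acetyl]-4-benzyl-1,3-oxazolidine-2-thione; 4 4-(tert-butyldimethylsilyloxy)benzaldehyde
Product: 6 (S)-3-[(2R,3R)-2-(allyloxy)-3-[4-(tert-butyldimethylsilyloxy)phenyl]-3-hydroxypropanoyl]-4-benzyl-1,3-oxazolidine-2-thione, via trichlorotitanium enolate 5 (not isolated)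
Conditions: TiCl4, i-Pr2NEt, CH2Cl2, −78 °C; then 4 precomplexed with TiCl4, −78 °C
Reagents that add atoms: none
Why: In this titanium-mediated anti-selective glycolate aldol addition the chelated Z-enolate should meet the TiCl4-activated aldehyde through an open transition state to give the 2,3-anti adduct, and the benzyl group of the auxiliary should shield one enolate face so that both new centres (the later C3 and C2) are R.

Step 3
Reactants: 6 (S)-3-[(2R,3R)-2-(allyloxy)-3-[4-(tert-butyldimethylsilyloxy)phenyl]-3-hydroxypropanoyl]-4-benzyl-1,3-oxazolidine-2-thione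
Product: 7 (2R,3R)-2-(allyloxy)-3-[4-(tert-butyldimethylsilyloxy)phenyl]-3-hydroxy-N-methoxy-N-methylpropanamide
Conditions: MeNHOMe·HCl, imidazole, CH2Cl2, rt
Reagents that add atoms: N,O-dimethylhydroxylamine hydrochloride, CNOC.Cl
Why: Direct aminolysis of the activated N-acyl oxazolidinethione should give the N-methoxy-N-methylamide under near-neutral conditions without touching either stereocentre, and returns the auxiliary.

Step 4
Reactants: 7 (2R,3R)-2-(allyloxy)-3-[4-(tert-butyldimethylsilyloxy)phenyl]-3-hydroxy-N-methoxy-N-methylpropanamide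
Product: 8 (2R,3R)-2-(allyloxy)-3-[4-(tert-butyldimethylsilyloxy)phenyl]-N-methoxy-N-methyl-3-(triethylsilyloxy)propanamide
Conditions: TESCl, imidazole, DMF, 0 °C → rt
Reagents that add atoms: chlorotriethylsilane, CC[Si](Cl)(CC)CC
Why: Silyl ether formation masks the benzylic alcohol against retro-aldol and O-acylation in the base steps, and the triethylsilyl group can later be removed by mild acid beside the aryl tert-butyldimethylsilyl ether.

Step 5
Reactants: 8 (2R,3R)-2-(allyloxy)-3-[4-(tert-butyldimethylsilyloxy)phenyl]-N-methoxy-N-methyl-3-(triethylsilyloxy)propanamide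
Product: 9 (3R,4R)-3-(allyloxy)-4-[4-(tert-butyldimethylsilyloxy)phenyl]-4-(triethylsilyloxy)butan-2-one
Conditions: MeMgBr, THF, −78 → 0 °C
Reagents that add atoms: methylmagnesium bromide, C[Mg]Br
Why: In this Weinreb ketone synthesis the chelated tetrahedral adduct should hold until quench, so the reaction stops at the methyl ketone and the α-centre is not enolized at low temperature.

Step 6
Reactants: 9 (3R,4R)-3-(allyloxy)-4-[4-(tert-butyldimethylsilyloxy)phenyl]-4-(triethylsilyloxy)butan-2-one; 10 diallyl oxalate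
Product: 12 allyl (5R,6R)-5-(allyloxy)-6-[4-(tert-butyldimethylsilyloxy)phenyl]-2,4-dioxo-6-(triethylsilyloxy)hexanoate, via lithium enolate 11 (not isolated)
Conditions: LiN(SiMe3)2, THF, −78 °C; then 10 (1.5 equiv), −78 → 0 °C
Reagents that add atoms: none
Why: In this crossed Claisen condensation kinetic deprotonation should occur at the methyl group and not at the hindered oxygenated methine, the oxalate cannot enolize, and the product is protected in the flask as its stabilized enolate.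

Step 7
Reactants: 12 allyl (5R,6R)-5-(allyloxy)-6-[4-(tert-butyldimethylsilyloxy)phenyl]-2,4-dioxo-6-(triethylsilyloxy)hexanoate
Product: 14 allyl (2R,3R)-3-(allyloxy)-2-[4-(tert-butyldimethylsilyloxy)phenyl]-4-oxo-3,4-dihydro-2H-pyran-6-carboxylate, via hydroxy diketo ester 13 (not isolated)
Conditions: AcOH–THF–H2O (3:1:1), rt; then TsOH·H2O (cat.), PhMe, 40 °C
Reagents that add atoms: none
Why: Acid should cleave only the triethylsilyl ether, after which the benzylic hydroxyl adds to the α-keto ester carbonyl (6-exo-trig hemiketal) and dehydration gives the vinylogous ester, the cyclodehydration known from chromone-2-carboxylate synthesis; it closes ring C without breaking a bond at C2 or C3.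

Step 8
Reactants: 14 allyl (2R,3R)-3-(allyloxy)-2-[4-(tert-butyldimethylsilyloxy)phenyl]-4-oxo-3,4-dihydro-2H-pyran-6-carboxylate
Product: 15 (2R,3R)-2-[4-(tert-butyldimethylsilyloxy)phenyl]-3-hydroxy-4-oxo-3,4-dihydro-2H-pyran-6-carboxylic acid
Conditions: Pd(PPh3)4 (cat.), 4-MeC6H4SO2H, CH2Cl2, rt
Reagents that add atoms: none
Why: In this Tsuji–Trost-type deallylation zerovalent palladium should ionize the allyl ester and, with acid assistance, the allyl ether, and the sulfinate traps each allyl unit as the sulfone under non-basic conditions that leave C3 and the aryl silyl ether alone.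

Step 9
Reactants: 15 (2R,3R)-2-[4-(tert-butyldimethylsilyloxy)phenyl]-3-hydroxy-4-oxo-3,4-dihydro-2H-pyran-6-carboxylic acid
Product: 17 (2R,3R)-3-(tert-butyldimethylsilyloxy)-2-[4-(tert-butyldimethylsilyloxy)phenyl]-4-oxo-3,4-dihydro-2H-pyran-6-carboxylic acid, via silyl ester 16 (not isolated)
Conditions: TBSOTf, 2,6-lutidine, CH2Cl2, −78 → 0 °C; then aq. citric acid, THF, rt
Reagents that add atoms: tert-butyldimethylsilyl triflate, CC(C)(C)[Si](C)(C)OS(=O)(=O)C(F)(F)F
Why: Silylation with the triflate and a weak pyridine base should cap the hindered α-hydroxy ketone without enolizing C3, and the silyl ester formed alongside is hydrolysed by mild aqueous acid while both silyl ethers stay.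

Step 10
Reactants: 17 (2R,3R)-3-(tert-butyldimethylsilyloxy)-2-[4-(tert-butyldimethylsilyloxy)phenyl]-4-oxo-3,4-dihydro-2H-pyran-6-carboxylic acid
Product: 19 (2R,3R)-6-(diazoacetyl)-3-(tert-butyldimethylsilyloxy)-2-[4-(tert-butyldimethylsilyloxy)phenyl]-2,3-dihydro-4H-pyran-4-one, via acid chloride 18 (not isolated)
Conditions: 1-chloro-N,N,2-trimethylprop-1-en-1-amine, CH2Cl2, 0 °C; then CH2N2 (3 equiv), Et2O, −10 °C
Reagents that add atoms: diazomethane, C=[N+]=[N-]
Why: This is the acylation of diazomethane used in the Arndt–Eistert sequence: the acid chloride is made under neutral conditions, a second equivalent of diazomethane takes up HCl, and at low temperature acylation should outrun dipolar cycloaddition to the enone.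

Step 11
Reactants: 20 geranyl bromide
Product: 21 (E)-5,9-dimethyldeca-4,8-dien-1-yne
Conditions: HC≡CMgBr (3 equiv), CuCl (cat.), THF, 0 °C → rt
Reagents that add atoms: ethynylmagnesium bromide, C#C[Mg]Br
Why: Copper-catalysed allylic substitution of a primary allylic bromide by an alkynyl Grignard reagent should occur at the α-carbon and keep the E-alkene, giving the skipped enyne.

Step 12
Reactants: 21 (E)-5,9-dimethyldeca-4,8-dien-1-yne
Product: 24 (E)-5,9-dimethyl-1-(triisopropylsilyloxy)deca-4,8-dien-1-yne, via lithium acetylide 22 (not isolated), via lithium ynolate 23 (not isolated)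
Conditions: n-BuLi, THF, −78 °C; LiOOt-Bu (from t-BuOOH and LiN(SiMe3)2), −78 → 0 °C; then TIPSOTf, −78 → 0 °C
Reagents that add atoms: tert-butyl hydroperoxide, CC(C)(C)OO; triisopropylsilyl triflate, CC(C)[Si](OS(=O)(=O)C(F)(F)F)(C(C)C)C(C)C
Why: Oxygen transfer from the lithium peroxide to the acetylide carbanion gives the ynolate, and the bulky silyl triflate should silylate it on oxygen (not on carbon) to the siloxyalkyne; the alkenes are inert to this nucleophilic oxidant.

Step 13
Reactants: 19 (2R,3R)-6-(diazoacetyl)-3-(tert-butyldimethylsilyloxy)-2-[4-(tert-butyldimethylsilyloxy)phenyl]-2,3-dihydro-4H-pyran-4-one; 24 (E)-5,9-dimethyl-1-(triisopropylsilyloxy)deca-4,8-dien-1-yne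
Product: 29 (2R,3R)-3-(tert-butyldimethylsilyloxy)-2-[4-(tert-butyldimethylsilyloxy)phenyl]-6-[(2E)-3,7-dimethylocta-2,6-dienyl]-5-hydroxy-7-(triisopropylsilyloxy)chroman-4-one, via vinylketene 25 (not isolated), via vinylcyclobutenone 26 (not isolated), via dienylketene 27 (not isolated), via cyclohexadienone 28 (not isolated)
Conditions: 24 (1.5 equiv), hν (medium-pressure Hg lamp, Pyrex), ClCH2CH2Cl, rt, until the diazo band is gone; then 80 °C
Reagents that add atoms: none
Why: Light expels N2 from 19 and the pyranone carbon C8a migrates to the carbene centre (Wolff rearrangement, C8–C8a) to give vinylketene 25. Its electrophilic carbonyl carbon (C5) should bond to the geranyl-bearing nucleophilic carbon of 24 and C8 to the silyloxy carbon in a [2+2] cycloaddition (C5–C6, C7–C8) that gives cyclobutenone 26. Four-electron electrocyclic opening of the C5–C8 bond then gives dienylketene 27, which closes ring A by six-electron disrotatory electrocyclization onto C4a (C4a–C5) and tautomerizes from 28 to the phenol. The closest known reaction type is the Danheiser benzannulation of α-diazo ketones with siloxyalkynes to resorcinol monosilyl ethers. No lasting stereocentre is formed, and C2, C3 and the geranyl alkenes meet no acid, base or electrophile. The selectivity needed is the orientation of the [2+2] step, which the oxygen polarization of the ynol silyl ether secures, so geranyl can end only on C6 between the new 5-hydroxyl (hydrogen-bonded to the C4 ketone) and the 7-silyloxy group.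

Step 14
Reactants: 29 (2R,3R)-3-(tert-butyldimethylsilyloxy)-2-[4-(tert-butyldimethylsilyloxy)phenyl]-6-[(2E)-3,7-dimethylocta-2,6-dienyl]-5-hydroxy-7-(triisopropylsilyloxy)chroman-4-one
Product: 30 bonnaniol, (2R,3R)-6-[(2E)-3,7-dimethylocta-2,6-dienyl]-3,5,7-trihydroxy-2-(4-hydroxyphenyl)chroman-4-one
Conditions: HF·pyridine, pyridine, THF, 0 °C → rt
Reagents that add atoms: none
Why: Fluoride-mediated desilylation in a pyridine-buffered medium should remove the two aryl silyl ethers and the secondary silyl ether without base-induced opening of ring C at C2/C3 or acid-induced cyclization of the geranyl chain onto a phenol.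

**Compound list**

1 | (S)-4-benzyl-1,3-oxazolidine-2-thione | S=C1N[C@@H](Cc2ccccc2)CO1 | starting material
2 | 2-(allyloxy)acetic acid | C=CCOCC(=O)O | starting material
3 | (S)-3-[2-(allyloxy)acetyl]-4-benzyl-1,3-oxazolidine-2-thione | C=CCOCC(=O)N1C(=S)OC[C@@H]1Cc1ccccc1 | intermediate
4 | 4-(tert-butyldimethylsilyloxy)benzaldehyde | O=Cc1ccc(O[Si](C)(C)C(C)(C)C)cc1 | starting material
5 | trichlorotitanium (Z)-enolate of 3 | Cl[Ti](Cl)(Cl)O/C(=C\OCC=C)N1C(=S)OC[C@@H]1Cc1ccccc1 | intermediate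
6 | (S)-3-[(2R,3R)-2-(allyloxy)-3-[4-(tert-butyldimethylsilyloxy)phenyl]-3-hydroxypropanoyl]-4-benzyl-1,3-oxazolidine-2-thione | C=CCO[C@H]([C@H](O)c1ccc(O[Si](C)(C)C(C)(C)C)cc1)C(=O)N1C(=S)OC[C@@H]1Cc1ccccc1 | intermediate
7 | (2R,3R)-2-(allyloxy)-3-[4-(tert-butyldimethylsilyloxy)phenyl]-3-hydroxy-N-methoxy-N-methylpropanamide | C=CCO[C@H]([C@H](O)c1ccc(O[Si](C)(C)C(C)(C)C)cc1)C(=O)N(C)OC | intermediate
8 | (2R,3R)-2-(allyloxy)-3-[4-(tert-butyldimethylsilyloxy)phenyl]-N-methoxy-N-methyl-3-(triethylsilyloxy)propanamide | C=CCO[C@H]([C@H](O[Si](CC)(CC)CC)c1ccc(O[Si](C)(C)C(C)(C)C)cc1)C(=O)N(C)OC | intermediate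
9 | (3R,4R)-3-(allyloxy)-4-[4-(tert-butyldimethylsilyloxy)phenyl]-4-(triethylsilyloxy)butan-2-one | C=CCO[C@H]([C@H](O[Si](CC)(CC)CC)c1ccc(O[Si](C)(C)C(C)(C)C)cc1)C(C)=O | intermediate
10 | diallyl oxalate | C=CCOC(=O)C(=O)OCC=C | starting material
11 | lithium enolate of 9 (methyl side) | [Li]OC(=C)[C@H](OCC=C)[C@H](O[Si](CC)(CC)CC)c1ccc(O[Si](C)(C)C(C)(C)C)cc1 | intermediate
12 | allyl (5R,6R)-5-(allyloxy)-6-[4-(tert-butyldimethylsilyloxy)phenyl]-2,4-dioxo-6-(triethylsilyloxy)hexanoate | C=CCOC(=O)C(=O)CC(=O)[C@H](OCC=C)[C@H](O[Si](CC)(CC)CC)c1ccc(O[Si](C)(C)C(C)(C)C)cc1 | intermediate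
13 | allyl (5R,6R)-5-(allyloxy)-6-[4-(tert-butyldimethylsilyloxy)phenyl]-6-hydroxy-2,4-dioxohexanoate | C=CCOC(=O)C(=O)CC(=O)[C@H](OCC=C)[C@H](O)c1ccc(O[Si](C)(C)C(C)(C)C)cc1 | intermediate
14 | allyl (2R,3R)-3-(allyloxy)-2-[4-(tert-butyldimethylsilyloxy)phenyl]-4-oxo-3,4-dihydro-2H-pyran-6-carboxylate | C=CCOC(=O)C1=CC(=O)[C@H](OCC=C)[C@@H](c2ccc(O[Si](C)(C)C(C)(C)C)cc2)O1 | intermediate
15 | (2R,3R)-2-[4-(tert-butyldimethylsilyloxy)phenyl]-3-hydroxy-4-oxo-3,4-dihydro-2H-pyran-6-carboxylic acid | O=C(O)C1=CC(=O)[C@H](O)[C@@H](c2ccc(O[Si](C)(C)C(C)(C)C)cc2)O1 | intermediate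
16 | tert-butyldimethylsilyl (2R,3R)-3-(tert-butyldimethylsilyloxy)-2-[4-(tert-butyldimethylsilyloxy)phenyl]-4-oxo-3,4-dihydro-2H-pyran-6-carboxylate | CC(C)(C)[Si](C)(C)OC(=O)C1=CC(=O)[C@H](O[Si](C)(C)C(C)(C)C)[C@@H](c2ccc(O[Si](C)(C)C(C)(C)C)cc2)O1 | intermediate
17 | (2R,3R)-3-(tert-butyldimethylsilyloxy)-2-[4-(tert-butyldimethylsilyloxy)phenyl]-4-oxo-3,4-dihydro-2H-pyran-6-carboxylic acid | O=C(O)C1=CC(=O)[C@H](O[Si](C)(C)C(C)(C)C)[C@@H](c2ccc(O[Si](C)(C)C(C)(C)C)cc2)O1 | intermediate
18 | (2R,3R)-3-(tert-butyldimethylsilyloxy)-2-[4-(tert-butyldimethylsilyloxy)phenyl]-4-oxo-3,4-dihydro-2H-pyran-6-carbonyl chloride | O=C(Cl)C1=CC(=O)[C@H](O[Si](C)(C)C(C)(C)C)[C@@H](c2ccc(O[Si](C)(C)C(C)(C)C)cc2)O1 | intermediate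
19 | (2R,3R)-6-(diazoacetyl)-3-(tert-butyldimethylsilyloxy)-2-[4-(tert-butyldimethylsilyloxy)phenyl]-2,3-dihydro-4H-pyran-4-one | [N-]=[N+]=CC(=O)C1=CC(=O)[C@H](O[Si](C)(C)C(C)(C)C)[C@@H](c2ccc(O[Si](C)(C)C(C)(C)C)cc2)O1 | intermediate
20 | geranyl bromide, (E)-1-bromo-3,7-dimethylocta-2,6-diene | CC(C)=CCC/C(C)=C/CBr | starting material
21 | (E)-5,9-dimethyldeca-4,8-dien-1-yne | C#CC/C=C(\C)CCC=C(C)C | intermediate
22 | lithium acetylide of 21 | [Li]C#CC/C=C(\C)CCC=C(C)C | intermediate
23 | lithium (E)-5,9-dimethyldeca-4,8-dien-1-yn-1-olate | [Li]OC#CC/C=C(\C)CCC=C(C)C | intermediate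
24 | (E)-5,9-dimethyl-1-(triisopropylsilyloxy)deca-4,8-dien-1-yne | CC(C)=CCC/C(C)=C/CC#CO[Si](C(C)C)(C(C)C)C(C)C | intermediate
25 | [(2R,3R)-3-(tert-butyldimethylsilyloxy)-2-[4-(tert-butyldimethylsilyloxy)phenyl]-4-oxo-3,4-dihydro-2H-pyran-6-yl]ketene | O=C=CC1=CC(=O)[C@H](O[Si](C)(C)C(C)(C)C)[C@@H](c2ccc(O[Si](C)(C)C(C)(C)C)cc2)O1 | intermediate
26 | 2-geranyl-4-[(2R,3R)-3-(tert-butyldimethylsilyloxy)-2-[4-(tert-butyldimethylsilyloxy)phenyl]-4-oxo-3,4-dihydro-2H-pyran-6-yl]-3-(triisopropylsilyloxy)cyclobut-2-en-1-one (both epimers at the ring carbon) | CC(C)=CCC/C(C)=C/CC1=C(O[Si](C(C)C)(C(C)C)C(C)C)C(C2=CC(=O)[C@H](O[Si](C)(C)C(C)(C)C)[C@@H](c3ccc(O[Si](C)(C)C(C)(C)C)cc3)O2)C1=O | intermediate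
27 | dienylketene from ring opening of 26, with the ketene carbon and the pyranyl group cis on the central alkene | CC(C)=CCC/C(C)=C/CC(=C=O)/C(O[Si](C(C)C)(C(C)C)C(C)C)=C\C1=CC(=O)[C@H](O[Si](C)(C)C(C)(C)C)[C@@H](c2ccc(O[Si](C)(C)C(C)(C)C)cc2)O1 | intermediate
28 | (2R,3R)-3-(tert-butyldimethylsilyloxy)-2-[4-(tert-butyldimethylsilyloxy)phenyl]-6-geranyl-7-(triisopropylsilyloxy)-2,3-dihydro-4aH-chromene-4,5-dione (keto tautomer of 29) | CC(C)=CCC/C(C)=C/CC1=C(O[Si](C(C)C)(C(C)C)C(C)C)C=C2O[C@H](c3ccc(O[Si](C)(C)C(C)(C)C)cc3)[C@@H](O[Si](C)(C)C(C)(C)C)C(=O)C2C1=O | intermediate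
29 | (2R,3R)-3-(tert-butyldimethylsilyloxy)-2-[4-(tert-butyldimethylsilyloxy)phenyl]-6-[(2E)-3,7-dimethylocta-2,6-dienyl]-5-hydroxy-7-(triisopropylsilyloxy)chroman-4-one | CC(C)=CCC/C(C)=C/Cc1c(O[Si](C(C)C)(C(C)C)C(C)C)cc2c(c1O)C(=O)[C@H](O[Si](C)(C)C(C)(C)C)[C@@H](c1ccc(O[Si](C)(C)C(C)(C)C)cc1)O2 | intermediate
30 | bonnaniol, (2R,3R)-6-[(2E)-3,7-dimethylocta-2,6-dienyl]-3,5,7-trihydroxy-2-(4-hydroxyphenyl)chroman-4-one | CC(C)=CCC/C(C)=C/Cc1c(O)cc2c(c1O)C(=O)[C@H](O)[C@@H](c1ccc(O)cc1)O2 | target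

**Counts and risks**

Total step count: 14. Longest linear sequence: 12 (steps 1 to 10, 13 and 14); steps 11 and 12 form the two-step side branch to the alkyne.

Steps most likely to fail, riskiest first:

Step 13. The vinylogous ester of 19 may be excited in competition with loss of N2 and undergo enone [2+2] photocycloaddition with the geranyl alkenes or the ynol ether, or the acyl-substituted vinylketene may be consumed before it meets the alkyne. The fallback sets out from 19 and comes back at 29, and makes the same ketene without light. Wolff rearrangement of 19 in water without irradiation (PhCO2Ag, Et3N, aq. THF) would give the homologous pyranylacetic acid F1. 1-Chloro-N,N,2-trimethylprop-1-en-1-amine would convert it into the pyranylacetyl chloride F2. Slow addition of Et3N to F2 and 24 in toluene at rt would generate 25 by dehydrochlorination, which is trapped by the alkyne to 26, and heating at 80 °C would carry 26 through 27 and 28 to 29.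

Step 2. The electron-rich aromatic aldehyde may give poor anti/syn or facial selectivity in the open transition state, and excess TiCl4 may ionize the benzylic titanium alkoxide. The fallback sets out from 4 and comes back at 15; it sets C2 by reagent control and brings in the C3 oxygen after ring C is closed, under substrate control. Methallylboration of 4 with (−)-Ipc2B(methallyl) (Et2O, −78 °C, ethanolamine work-up), which adds to the Si face, would give the (S)-homoallylic alcohol F3. TESCl and imidazole would give its triethylsilyl ether F4, and ozonolysis (O3, then PPh3) the β-silyloxy methyl ketone F5. LiN(SiMe3)2 would form the lithium enolate F6, and 10 would acylate it to the diketo ester F7. AcOH–THF–H2O would free the hydroxy diketo ester F8, and TsOH would close it to the (S)-pyranone allyl ester F9. LiN(SiMe3)2 at −78 °C would give the lithium enolate F10, and 2-(phenylsulfonyl)-3-phenyloxaziridine, approaching anti to the C2 aryl group, would give the trans 3-hydroxy pyranone allyl ester F11. Pd(PPh3)4 with morpholine would then cleave the allyl ester to 15.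

Step 8. The hindered secondary allyl ether next to the ketone may be cleaved only in part, or the sulfinate may add to the vinylogous ester. The fallback sets out from 8 and comes back at 17; it exchanges the ether for the silyl ether before ring C exists and uses isomerization and hydrolysis in place of π-allyl chemistry. [Ir(cod)(PMePh2)2]PF6 (activated with H2, THF) would isomerize 8 to the propenyl ether F12, and HgCl2 with HgO in aqueous acetone would hydrolyse it to the α-hydroxy amide F13. TBSOTf with 2,6-lutidine would give the silyl ether amide F14, and MeMgBr the bis-silyl methyl ketone F15. LiN(SiMe3)2 would form the lithium enolate F16, which 10 acylates to the diketo ester F17. AcOH–THF–H2O would remove only the triethylsilyl group to give the hydroxy diketo ester F18, TsOH would close it to the 3-silyloxy pyranone allyl ester F19, and Pd(PPh3)4 with morpholine would cleave the allyl ester to 17.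

**Further compounds**

F1 | step 13 | 2-[(2R,3R)-3-(tert-butyldimethylsilyloxy)-2-[4-(tert-butyldimethylsilyloxy)phenyl]-4-oxo-3,4-dihydro-2H-pyran-6-yl]acetic acid | OC(=O)CC1=CC(=O)[C@H](O[Si](C)(C)C(C)(C)C)[C@@H](c2ccc(O[Si](C)(C)C(C)(C)C)cc2)O1
F2 | step 13 | 2-[(2R,3R)-3-(tert-butyldimethylsilyloxy)-2-[4-(tert-butyldimethylsilyloxy)phenyl]-4-oxo-3,4-dihydro-2H-pyran-6-yl]acetyl chloride | ClC(=O)CC1=CC(=O)[C@H](O[Si](C)(C)C(C)(C)C)[C@@H](c2ccc(O[Si](C)(C)C(C)(C)C)cc2)O1
F3 | step 2 | (S)-1-[4-(tert-butyldimethylsilyloxy)phenyl]-3-methylbut-3-en-1-ol | C=C(C)C[C@H](O)c1ccc(O[Si](C)(C)C(C)(C)C)cc1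
F4 | step 2 | (S)-tert-butyldimethyl[4-[3-methyl-1-(triethylsilyloxy)but-3-enyl]phenoxy]silane | C=C(C)C[C@H](O[Si](CC)(CC)CC)c1ccc(O[Si](C)(C)C(C)(C)C)cc1
F5 | step 2 | (S)-4-[4-(tert-butyldimethylsilyloxy)phenyl]-4-(triethylsilyloxy)butan-2-one | CC(=O)C[C@H](O[Si](CC)(CC)CC)c1ccc(O[Si](C)(C)C(C)(C)C)cc1
F6 | step 2 | lithium enolate of F5 (methyl side) | [Li]OC(=C)C[C@H](O[Si](CC)(CC)CC)c1ccc(O[Si](C)(C)C(C)(C)C)cc1
F7 | step 2 | allyl (S)-6-[4-(tert-butyldimethylsilyloxy)phenyl]-2,4-dioxo-6-(triethylsilyloxy)hexanoate | C=CCOC(=O)C(=O)CC(=O)C[C@H](O[Si](CC)(CC)CC)c1ccc(O[Si](C)(C)C(C)(C)C)cc1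
F8 | step 2 | allyl (S)-6-[4-(tert-butyldimethylsilyloxy)phenyl]-6-hydroxy-2,4-dioxohexanoate | C=CCOC(=O)C(=O)CC(=O)C[C@H](O)c1ccc(O[Si](C)(C)C(C)(C)C)cc1
F9 | step 2 | allyl (S)-2-[4-(tert-butyldimethylsilyloxy)phenyl]-4-oxo-3,4-dihydro-2H-pyran-6-carboxylate | C=CCOC(=O)C1=CC(=O)C[C@@H](c2ccc(O[Si](C)(C)C(C)(C)C)cc2)O1
F10 | step 2 | lithium enolate of F9 (C3–C4) | [Li]OC1=C[C@@H](c2ccc(O[Si](C)(C)C(C)(C)C)cc2)OC(C(=O)OCC=C)=C1
F11 | step 2 | allyl (2R,3R)-2-[4-(tert-butyldimethylsilyloxy)phenyl]-3-hydroxy-4-oxo-3,4-dihydro-2H-pyran-6-carboxylate | C=CCOC(=O)C1=CC(=O)[C@H](O)[C@@H](c2ccc(O[Si](C)(C)C(C)(C)C)cc2)O1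
F12 | step 8 | (2R,3R)-3-[4-(tert-butyldimethylsilyloxy)phenyl]-N-methoxy-N-methyl-2-[(E)-prop-1-enyloxy]-3-(triethylsilyloxy)propanamide | C/C=C/O[C@H]([C@H](O[Si](CC)(CC)CC)c1ccc(O[Si](C)(C)C(C)(C)C)cc1)C(=O)N(C)OC
F13 | step 8 | (2R,3R)-3-[4-(tert-butyldimethylsilyloxy)phenyl]-2-hydroxy-N-methoxy-N-methyl-3-(triethylsilyloxy)propanamide | O[C@H]([C@H](O[Si](CC)(CC)CC)c1ccc(O[Si](C)(C)C(C)(C)C)cc1)C(=O)N(C)OC
F14 | step 8 | (2R,3R)-2-(tert-butyldimethylsilyloxy)-3-[4-(tert-butyldimethylsilyloxy)phenyl]-N-methoxy-N-methyl-3-(triethylsilyloxy)propanamide | CC(C)(C)[Si](C)(C)O[C@H]([C@H](O[Si](CC)(CC)CC)c1ccc(O[Si](C)(C)C(C)(C)C)cc1)C(=O)N(C)OC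
F15 | step 8 | (3R,4R)-3-(tert-butyldimethylsilyloxy)-4-[4-(tert-butyldimethylsilyloxy)phenyl]-4-(triethylsilyloxy)butan-2-one | CC(=O)[C@H](O[Si](C)(C)C(C)(C)C)[C@H](O[Si](CC)(CC)CC)c1ccc(O[Si](C)(C)C(C)(C)C)cc1
F16 | step 8 | lithium enolate of F15 (methyl side) | [Li]OC(=C)[C@H](O[Si](C)(C)C(C)(C)C)[C@H](O[Si](CC)(CC)CC)c1ccc(O[Si](C)(C)C(C)(C)C)cc1
F17 | step 8 | allyl (5R,6R)-5-(tert-butyldimethylsilyloxy)-6-[4-(tert-butyldimethylsilyloxy)phenyl]-2,4-dioxo-6-(triethylsilyloxy)hexanoate | C=CCOC(=O)C(=O)CC(=O)[C@H](O[Si](C)(C)C(C)(C)C)[C@H](O[Si](CC)(CC)CC)c1ccc(O[Si](C)(C)C(C)(C)C)cc1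
F18 | step 8 | allyl (5R,6R)-5-(tert-butyldimethylsilyloxy)-6-[4-(tert-butyldimethylsilyloxy)phenyl]-6-hydroxy-2,4-dioxohexanoate | C=CCOC(=O)C(=O)CC(=O)[C@H](O[Si](C)(C)C(C)(C)C)[C@H](O)c1ccc(O[Si](C)(C)C(C)(C)C)cc1
F19 | step 8 | allyl (2R,3R)-3-(tert-butyldimethylsilyloxy)-2-[4-(tert-butyldimethylsilyloxy)phenyl]-4-oxo-3,4-dihydro-2H-pyran-6-carboxylate | C=CCOC(=O)C1=CC(=O)[C@H](O[Si](C)(C)C(C)(C)C)[C@@H](c2ccc(O[Si](C)(C)C(C)(C)C)cc2)O1
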